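**Retrosynthetic overview**

- The hydroquinone of the target is taken back to a quinone and then to a 5-hydroxy-8-methoxychromanone; the C4 ketone is taken back to a silyl-protected benzylic carbinol.
- The strategy rests on the benzene ring C4a–C5–C6–C7–C8–C8a. It carries oxygens para to each other on C5 and C8 and hydrogen on C6 and C7, and is fused through C8a(–O1)=C4a to the pyran ring. This is the 4-alkoxyphenol that an α-alkoxyalkenyl chromium carbene, an alkyne and CO assemble (bonds C8–C7, C6–C5, C5–C4a).
- The carbene carbon is attached to C6 of a 2-pentadecyl-4-silyloxy-3,4-dihydro-2H-pyran. This pyran comes from the enantioselective hetero-Diels–Alder adduct of hexadecanal and the Danishefsky diene, which sets C2.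
- Ring order: pyran ring first (cycloaddition), benzene ring second (benzannulation onto the enol ether double bond); ketone and free hydroquinone are revealed last.

Key step: step 5

Assumption: the catalyst made from Ti(OiPr)4 and (S)-BINOL is taken to direct the diene to the Si face of a straight-chain aldehyde (the sense it shows in the related allylation), which gives R at C2; if the sense proves opposite, (R)-BINOL is used.

**Route**

Step 1
Reactants: 1 hexadecanal; 2 Danishefsky diene, (E)-1-methoxy-3-(trimethylsilyloxy)buta-1,3-diene
Product: 4 (R)-2-pentadecyl-2,3-dihydro-4H-pyran-4-one, via Mukaiyama aldol adduct 3 (not isolated)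
Conditions: (S)-BINOL (20 mol %), Ti(OiPr)4 (10 mol %), 4 Å MS, Et2O, −20 °C; then CF3CO2H, CH2Cl2, 0 °C
Reagents that add atoms: none
Why: Catalytic enantioselective hetero-Diels–Alder reaction in its Mukaiyama aldol/cyclisation form, in which the chiral titanium binaphtholate Lewis acid exposes the Si face of the aldehyde to the diene and so sets C2 as R, and acid then closes the ring by oxa-Michael addition with loss of methanol and the silyl group.

Step 2
Reactants: 4 (R)-2-pentadecyl-2,3-dihydro-4H-pyran-4-one
Product: 5 (2R,4S)-2-pentadecyl-3,4-dihydro-2H-pyran-4-ol (cis)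
Conditions: NaBH4, CeCl3·7H2O, MeOH, −78 °C; NaHCO3 work-up
Reagents that add atoms: none
Why: Luche 1,2-reduction of the vinylogous ester carbonyl, with axial hydride delivery to the half-chair that holds the C2 chain pseudo-equatorial, which should give the cis (pseudo-equatorial) allylic alcohol, a temporary centre that is erased in step 7.

Step 3
Reactants: 5 (2R,4S)-2-pentadecyl-3,4-dihydro-2H-pyran-4-ol
Product: 6 triisopropyl{[(2R,4S)-2-pentadecyl-3,4-dihydro-2H-pyran-4-yl]oxy}silane
Conditions: iPr3SiCl, imidazole, DMAP (cat.), DMF, rt
Reagents that add atoms: chlorotriisopropylsilane, CC(C)[Si](Cl)(C(C)C)C(C)C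
Why: Base-mediated silylation of the secondary allylic alcohol without acid (which the enol ether would not bear), the triisopropylsilyl group being chosen because it has no Si–CH3 group to be metalated and withstands tert-butyllithium.

Step 4
Reactants: 6 triisopropyl{[(2R,4S)-2-pentadecyl-3,4-dihydro-2H-pyran-4-yl]oxy}silane; 7 chromium hexacarbonyl Cr(CO)6
Product: 10 pentacarbonyl{methoxy[(2R,4S)-2-pentadecyl-4-(triisopropylsilyloxy)-3,4-dihydro-2H-pyran-6-yl]methylidene}chromium, via vinyllithium 8 (not isolated), via lithium acyl chromate 9 (not isolated)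
Conditions: t-BuLi, THF, −78 → 0 °C; Cr(CO)6, THF, −78 °C → rt; solvent exchange; Me3OBF4, CH2Cl2, 0 °C
Reagents that add atoms: trimethyloxonium tetrafluoroborate, C[O+](C)C.F[B-](F)(F)F
Why: Fischer carbene synthesis, in which the enol ether C6–H (the sp2 C–H next to the ring oxygen, metalated as in silylated glycals) is removed by tert-butyllithium, the vinyllithium adds to a carbonyl ligand of Cr(CO)6, and the hard oxonium salt methylates the acyl chromate on oxygen.

Step 5
Reactants: 10 pentacarbonyl{methoxy[(2R,4S)-2-pentadecyl-4-(triisopropylsilyloxy)-3,4-dihydro-2H-pyran-6-yl]methylidene}chromium; 11 trimethylsilylacetylene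
Product: 14 (2R,4S)-8-methoxy-2-pentadecyl-4-(triisopropylsilyloxy)-5-(trimethylsilyloxy)chroman, via cyclohexadienone chromium complex 12 (not isolated), via arene chromium tricarbonyl complex 13 (not isolated)
Conditions: Me3SiC≡CH (3 equiv), degassed THF, 50 °C, sealed tube, Ar; then air, daylight, Et2O, rt; crude product taken on
Reagents that add atoms: none
Why: This is a Dötz benzannulation: thermal loss of one CO from 10 is followed by insertion of the alkyne into the Cr=C bond, insertion of a CO ligand, and a thermal disrotatory 6π-electrocyclisation that forms C5–C4a and so closes the six-membered carbocycle onto the C8a=C4a enol ether bond as dienone 12, in which C8 (carbene carbon) and C5 (inserted CO) come from carbonyl ligands and C6 and C7 from the alkyne (new bonds C8–C7, C6–C5, C5–C4a). The closest known reactions are the benzannulations of 2-dihydropyranyl and glycal-derived methoxycarbene chromium complexes with alkynes to chroman hydroquinone monoethers, and those of alkenyl carbene complexes with silylalkynes used in place of acetylene. Dienone 12 should aromatise by passage of the C4a hydrogen to C6 and a 1,3-shift of silicon from C6 to the oxygen on C5, which leaves the silyl ether as arene complex 13, and air then oxidises the chromium tricarbonyl unit away. No lasting stereocentre is made, since the sp3 centre C4a of 12 and the planar chirality of 13 both disappear, while C2 and C4 lie outside the reacting atoms. The step needs chemoselectivity for CO insertion (phenol) over cyclopentannulation and furan formation, which is secured by chromium as the metal, the methoxy group on the carbene carbon, the s-cis-locked electron-rich enol ether double bond and the ether solvent, and it needs silicon on C6 next to the new oxygen, which the usual preference of a terminal alkyne to place its large end beside the CO-derived carbon secures. Simple enolisation of 12 would instead leave silicon on C6, a case covered by the fallback.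

Step 6
Reactants: 14 (2R,4S)-8-methoxy-2-pentadecyl-4-(triisopropylsilyloxy)-5-(trimethylsilyloxy)chroman
Product: 15 (2R,4S)-8-methoxy-2-pentadecylchromane-4,5-diol
Conditions: Bu4NF, AcOH, THF, 0 °C → rt
Reagents that add atoms: none
Why: Fluoride-mediated desilylation driven by the strength of the Si–F bond should cleave the aryl trimethylsilyl ether at once and the benzylic triisopropylsilyl ether more slowly, the acetic acid buffer keeping the electron-rich phenol from base-promoted air oxidation.

Step 7
Reactants: 15 (2R,4S)-8-methoxy-2-pentadecylchromane-4,5-diol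
Product: 16 (R)-5-hydroxy-8-methoxy-2-pentadecylchroman-4-one
Conditions: activated MnO2 (excess), CH2Cl2, rt
Reagents that add atoms: none
Why: Manganese dioxide oxidation is selective for the benzylic carbinol and should leave the p-methoxyphenol untouched under neutral conditions, giving the hydrogen-bonded 5-hydroxychromanone and removing the temporary C4 centre without touching C2.

Step 8
Reactants: 16 (R)-5-hydroxy-8-methoxy-2-pentadecylchroman-4-one
Product: 17 (R)-2-pentadecyl-2,3-dihydro-4H-chromene-4,5,8-trione
Conditions: (NH4)2Ce(NO3)6 (2.2 equiv), MeCN/H2O, 0 °C, 5–10 min; extracted into EtOAc and used at once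
Reagents that add atoms: water, O
Why: Oxidative demethylation of a p-methoxyphenol by tetravalent cerium (two one-electron oxidations, addition of water at C8 and loss of methanol) should give the quinone, kept cold, brief and free of base because the quinone oxygen on C8a is a good leaving group for retro-oxa-Michael opening.

Step 9
Reactants: 17 (R)-2-pentadecyl-2,3-dihydro-4H-chromene-4,5,8-trione
Product: 18 (R)-5,8-dihydroxy-2-pentadecylchroman-4-one (target)
Conditions: Na2S2O4 (excess), H2O/EtOAc, rt, N2
Reagents that add atoms: none
Why: Two-electron reduction of the quinone by dithionite in a neutral two-phase system should give the hydroquinone without reducing the C4 ketone or disturbing C2.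

**Compound list**

1 | hexadecanal | CCCCCCCCCCCCCCCC=O | starting material
2 | Danishefsky diene, (E)-1-methoxy-3-(trimethylsilyloxy)buta-1,3-diene | CO/C=C/C(=C)O[Si](C)(C)C | starting material
3 | (5R,1E)-1-methoxy-5-(trimethylsilyloxy)icos-1-en-3-one (Mukaiyama aldol adduct, not isolated) | CCCCCCCCCCCCCCC[C@@H](O[Si](C)(C)C)CC(=O)/C=C/OC | intermediate
4 | (R)-2-pentadecyl-2,3-dihydro-4H-pyran-4-one | CCCCCCCCCCCCCCC[C@@H]1CC(=O)C=CO1 | intermediate
5 | (2R,4S)-2-pentadecyl-3,4-dihydro-2H-pyran-4-ol (cis) | CCCCCCCCCCCCCCC[C@@H]1C[C@H](O)C=CO1 | intermediate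
6 | triisopropyl{[(2R,4S)-2-pentadecyl-3,4-dihydro-2H-pyran-4-yl]oxy}silane | CCCCCCCCCCCCCCC[C@@H]1C[C@H](O[Si](C(C)C)(C(C)C)C(C)C)C=CO1 | intermediate
7 | chromium hexacarbonyl Cr(CO)6 | O=C=[Cr](=C=O)(=C=O)(=C=O)(=C=O)=C=O | starting material
8 | [(2R,4S)-2-pentadecyl-4-(triisopropylsilyloxy)-3,4-dihydro-2H-pyran-6-yl]lithium (not isolated) | CCCCCCCCCCCCCCC[C@@H]1C[C@H](O[Si](C(C)C)(C(C)C)C(C)C)C=C([Li])O1 | intermediate
9 | lithium pentacarbonyl{[(2R,4S)-2-pentadecyl-4-(triisopropylsilyloxy)-3,4-dihydro-2H-pyran-6-yl]carbonyl}chromate (not isolated) | CCCCCCCCCCCCCCC[C@@H]1C[C@H](O[Si](C(C)C)(C(C)C)C(C)C)C=C(O1)C([O-])=[Cr](=C=O)(=C=O)(=C=O)(=C=O)=C=O.[Li+] | intermediate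
10 | pentacarbonyl{methoxy[(2R,4S)-2-pentadecyl-4-(triisopropylsilyloxy)-3,4-dihydro-2H-pyran-6-yl]methylidene}chromium | CCCCCCCCCCCCCCC[C@@H]1C[C@H](O[Si](C(C)C)(C(C)C)C(C)C)C=C(O1)C(OC)=[Cr](=C=O)(=C=O)(=C=O)(=C=O)=C=O | intermediate
11 | trimethylsilylacetylene | C#C[Si](C)(C)C | starting material
12 | chromium tricarbonyl complex of (2R,4S)-8-methoxy-2-pentadecyl-4-(triisopropylsilyloxy)-6-(trimethylsilyl)-2,3,4,4a-tetrahydro-5H-chromen-5-one (C4a configuration undefined, not isolated; written as ligand plus Cr(CO)3 fragment) | CCCCCCCCCCCCCCC[C@@H]1C[C@H](O[Si](C(C)C)(C(C)C)C(C)C)C2C(=O)C([Si](C)(C)C)=CC(OC)=C2O1.O=C=[Cr](=C=O)=C=O | intermediate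
13 | tricarbonyl[η6-(2R,4S)-8-methoxy-2-pentadecyl-4-(triisopropylsilyloxy)-5-(trimethylsilyloxy)chroman]chromium (not isolated; written as arene plus Cr(CO)3 fragment) | CCCCCCCCCCCCCCC[C@@H]1C[C@H](O[Si](C(C)C)(C(C)C)C(C)C)c2c(O[Si](C)(C)C)ccc(OC)c2O1.O=C=[Cr](=C=O)=C=O | intermediate
14 | (2R,4S)-8-methoxy-2-pentadecyl-4-(triisopropylsilyloxy)-5-(trimethylsilyloxy)chroman | CCCCCCCCCCCCCCC[C@@H]1C[C@H](O[Si](C(C)C)(C(C)C)C(C)C)c2c(O[Si](C)(C)C)ccc(OC)c2O1 | intermediate
15 | (2R,4S)-8-methoxy-2-pentadecylchromane-4,5-diol | CCCCCCCCCCCCCCC[C@@H]1C[C@H](O)c2c(O)ccc(OC)c2O1 | intermediate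
16 | (R)-5-hydroxy-8-methoxy-2-pentadecylchroman-4-one | CCCCCCCCCCCCCCC[C@@H]1CC(=O)c2c(O)ccc(OC)c2O1 | intermediate
17 | (R)-2-pentadecyl-2,3-dihydro-4H-chromene-4,5,8-trione | CCCCCCCCCCCCCCC[C@@H]1CC(=O)C2=C(O1)C(=O)C=CC2=O | intermediate
18 | (R)-5,8-dihydroxy-2-pentadecylchroman-4-one | CCCCCCCCCCCCCCC[C@@H]1CC(=O)c2c(O)ccc(O)c2O1 | target

**Totals and risks**

Total step count: 9. Longest linear sequence: 9 steps (1 to 18).

Steps most likely to fail, in order of risk:

Step 5. Enolisation of dienone 12 may outrun the hydrogen and silicon shifts, so that silicon stays on C6; fluoride in step 6 would then free only the oxygen on C4 and C6 would remain silylated. The fallback removes silicon by electrophilic ipso-substitution at a later, acid-tolerant stage instead of by fluoride. It sets out from 10 (with 11): the benzannulation, worked up as before, would give (2R,4S)-8-methoxy-2-pentadecyl-4-(triisopropylsilyloxy)-6-(trimethylsilyl)chroman-5-ol F1. Bu4NF/AcOH in THF would remove only the triisopropylsilyl group to give (2R,4S)-8-methoxy-2-pentadecyl-6-(trimethylsilyl)chromane-4,5-diol F2. MnO2 in CH2Cl2 would give (R)-5-hydroxy-8-methoxy-2-pentadecyl-6-(trimethylsilyl)chroman-4-one F3. CF3CO2H in CH2Cl2 at 0 °C would then protodesilylate C6, which is ortho to the C5 hydroxyl and para to O1 and therefore strongly activated for ipso-protonation. The chromanone tolerates this acid, whereas the benzylic C4 ethers and carbinols before it would ionise. The fallback comes back to the route at 16.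

Step 4. Metalation at C6 may be incomplete, and surplus tert-butyllithium may be carried into the Cr(CO)6 addition and be consumed there in forming a tert-butyl carbene complex, so that 10 would form in low amount and impure. The fallback separates metalation from carbene formation through an isolable stannane. It sets out from 6: metalation with n-BuLi/KOtBu (Schlosser base) in THF at −78 °C and quenching with Bu3SnCl would give tributyl[(2R,4S)-2-pentadecyl-4-(triisopropylsilyloxy)-3,4-dihydro-2H-pyran-6-yl]stannane F4, purified on triethylamine-washed silica. Tin–lithium exchange with one equivalent of n-BuLi in THF at −78 °C would then give vinyllithium 8 free of other bases. Cr(CO)6 and Me3OBF4 as in step 4 bring the route back at 10.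

Step 8. The acylquinone 17 may open by retro-oxa-Michael elimination (enolisation at C3 and expulsion of the hydroxyquinone oxygen from C2) or be attacked by nucleophiles during oxidation and work-up, with loss of the ring or of the C2 configuration. The fallback avoids the quinone by non-oxidative ether cleavage. It sets out from 16: BBr3 in CH2Cl2 at −78 → 0 °C should bind the 5-hydroxy/4-keto chelate and then cleave the 8-methoxy group by bromide attack on methyl, O1 being a poorly basic vinylogous ester oxygen; aqueous work-up would give 18 directly. The fallback comes back to the route at 18 and makes no compound outside the list (none, F0).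

**Further compounds**

F1 | step 5 | (2R,4S)-8-methoxy-2-pentadecyl-4-(triisopropylsilyloxy)-6-(trimethylsilyl)chroman-5-ol | CCCCCCCCCCCCCCC[C@@H]1C[C@H](O[Si](C(C)C)(C(C)C)C(C)C)c2c(O)c([Si](C)(C)C)cc(OC)c2O1
F2 | step 5 | (2R,4S)-8-methoxy-2-pentadecyl-6-(trimethylsilyl)chromane-4,5-diol | CCCCCCCCCCCCCCC[C@@H]1C[C@H](O)c2c(O)c([Si](C)(C)C)cc(OC)c2O1
F3 | step 5 | (R)-5-hydroxy-8-methoxy-2-pentadecyl-6-(trimethylsilyl)chroman-4-one | CCCCCCCCCCCCCCC[C@@H]1CC(=O)c2c(O)c([Si](C)(C)C)cc(OC)c2O1
F4 | step 4 | tributyl[(2R,4S)-2-pentadecyl-4-(triisopropylsilyloxy)-3,4-dihydro-2H-pyran-6-yl]stannane | CCCCCCCCCCCCCCC[C@@H]1C[C@H](O[Si](C(C)C)(C(C)C)C(C)C)C=C(O1)[Sn](CCCC)(CCCC)CCCC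
F0 | step 8 | none | none
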